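**Plan**

1. Ring numbering used here: C1 (stereocentre), C2H2, C3H=C4(CH3), C5H2, C6H2, back to C1; the exocyclic carbon Ca carries =CH2 and the chain. The retrosynthesis cuts Ca=CH2 (ketone methylenation), then Ca–chain (Weinreb ketone synthesis), then the ring bonds C5–C6 and C3=C4 in one event; in the chain it cuts the (Z)-olefin (carbocupration) and the three methyl-bearing centres (hydrogenation).
2. Enabling feature: C2–C3=C4(CH3)–C5 of the cyclohexene is a prenyl group in disguise (C5 is a former prenyl methyl) and C6 lies β to the carbonyl-level carbon Ca. The ring is therefore an open-chain 2-(halomethyl)-5-methylhex-4-enoyl unit folded from C6 onto C5 with allylic transposition; the acyl group on C1 activates C6 and later takes the chain.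
3. Ring, forward: an oxazolidinone auxiliary sets C1 by hydroxymethylation; iodide; transposing ene-type chlorination of the prenyl olefin; zinc insertion and copper-catalysed intramolecular SN2′ closure (new C5–C6 σ bond, new C3=C4 π bond); Weinreb amide.
4. Chain, forward: one iridium-catalysed asymmetric hydrogenation of all-(E)-geranylgeraniol sets the three (S) methyl centres by catalyst control; one-carbon homologation; a three-component carbocupration (alkylcopper, propyne, oxirane) fixes the (Z)-trisubstituted olefin.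
5. Union: homoallylic alkyllithium plus ring Weinreb amide, then non-basic methylenation; after step 2 the conditions avoid enolising C1, and its CIP label changes only through priority changes.

Key step: step 5

Remark: 5-methylhex-4-enoic acid (2) and (2E,6E,10E)-geranylgeraniol (12) are taken as commercial; the chloride-bearing carbon of 8 is carried as both epimers because it becomes sp2 in step 5.

**Route**

Step 1
Reactants: 1 (R)-4-benzyloxazolidin-2-one and 2 5-methylhex-4-enoic acid
Product: 4 (R)-4-benzyl-3-(5-methylhex-4-enoyl)oxazolidin-2-one, via mixed pivalic anhydride 3 (not isolated)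
Conditions: t-BuCOCl, Et3N, THF, −20 °C; then LiCl, 1, −20 → 25 °C
Reagents that add atoms: none
Why: N-acylation of the auxiliary through the mixed anhydride (LiCl/Et3N activation) should load the prenyl-bearing acyl chain without forming a stereocentre.

Step 2
Reactants: 4 (R)-4-benzyl-3-(5-methylhex-4-enoyl)oxazolidin-2-one
Product: 6 (R)-4-benzyl-3-[(2S)-2-(hydroxymethyl)-5-methylhex-4-enoyl]oxazolidin-2-one, via chlorotitanium enolate 5 (not isolated)
Conditions: TiCl4, i-Pr2NEt, CH2Cl2, 0 °C; then 1,3,5-trioxane, TiCl4, 0 °C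
Reagents that add atoms: 1,3,5-trioxane (formaldehyde source), C1OCOCO1
Why: Evans-type auxiliary-controlled hydroxymethylation (aldol-type addition of a titanium enolate to formaldehyde), in which the chelated (Z)-enolate 5 should be attacked on the face opposite the benzyl group, setting ring C1 (2S here) and introducing ring carbon C6.

Step 3
Reactants: 6 (R)-4-benzyl-3-[(2S)-2-(hydroxymethyl)-5-methylhex-4-enoyl]oxazolidin-2-one
Product: 7 (R)-4-benzyl-3-[(2R)-2-(iodomethyl)-5-methylhex-4-enoyl]oxazolidin-2-one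
Conditions: I2, PPh3, imidazole, CH2Cl2, 0 → 25 °C
Reagents that add atoms: iodine, II
Why: Appel iodination of the primary alcohol is an SN2 process at CH2 and should leave the adjacent stereocentre untouched (the descriptor becomes R only through CIP priority).

Step 4
Reactants: 7 (R)-4-benzyl-3-[(2R)-2-(iodomethyl)-5-methylhex-4-enoyl]oxazolidin-2-one
Product: 8 (R)-4-benzyl-3-[(2R,4RS)-4-chloro-2-(iodomethyl)-5-methylhex-5-enoyl]oxazolidin-2-one
Conditions: N-chlorosuccinimide, PhSeCl (10 mol %), CH2Cl2, 25 °C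
Reagents that add atoms: N-chlorosuccinimide, O=C1CCC(=O)N1Cl
Why: Selenium-catalysed ene-type allylic chlorination of a trisubstituted olefin should give the transposed secondary allylic chloride next to a new 1,1-disubstituted olefin; the C–Cl centre forms unselectively and is erased in step 5.

Step 5
Reactants: 8 (R)-4-benzyl-3-[(2R,4RS)-4-chloro-2-(iodomethyl)-5-methylhex-5-enoyl]oxazolidin-2-one
Product: 10 (R)-4-benzyl-3-[(1R)-4-methylcyclohex-3-ene-1-carbonyl]oxazolidin-2-one, via alkylzinc iodide 9 (not isolated)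
Conditions: Zn dust (Me3SiCl-activated), DMF, 0 → 25 °C; then CuBr·SMe2 (10 mol %), −20 → 25 °C
Reagents that add atoms: none
Why: Zinc should insert into the primary C–I bond, helped by chelation to the β-imide carbonyl, to give alkylzinc iodide 9, which transmetalates to monovalent copper. The alkylcopper should attack the terminal CH2 (C5) of the isopropenyl group anti to the departing chloride (SN2′) through a trivalent-copper σ-allyl species, whose reductive elimination forms the C5–C6 σ bond while the double bond moves into the ring as C3=C4. The closest known reaction type is the copper-catalysed SN2′ allylation of β-carbonyl alkylzinc iodides with allylic chlorides, applied here within one molecule. The cyclohexene closes in a 6-endo-trig mode with respect to the attacked olefin, whereas direct SN2 at C3 would be a 4-exo closure and is geometrically disfavoured. No stereocentre is created: C1 is a spectator that the non-basic zinc and copper species should not enolise, and the chloride-bearing carbon becomes sp2, so both epimers of 8 should converge on one product. The step needs chemoselective insertion into C–I beside the allylic C–Cl and γ-selective attack; the carbonyl-activated iodide at 0 °C should secure the first and the ring-size constraint the second.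

Step 6
Reactants: 10 (R)-4-benzyl-3-[(1R)-4-methylcyclohex-3-ene-1-carbonyl]oxazolidin-2-one
Product: 11 (1R)-N-methoxy-N,4-dimethylcyclohex-3-ene-1-carboxamide
Conditions: MeNH(OMe)·HCl, AlMe3, CH2Cl2, 0 → 25 °C
Reagents that add atoms: N,O-dimethylhydroxylamine hydrochloride, CNOC.Cl
Why: Aluminium-amide transamination (Weinreb amide formation) should cleave the exocyclic imide carbonyl under Lewis-acidic, non-epimerising conditions and release the auxiliary.

Step 7
Reactants: 12 (2E,6E,10E)-3,7,11,15-tetramethylhexadeca-2,6,10,14-tetraen-1-ol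
Product: 13 (3S,7S,11S)-3,7,11,15-tetramethylhexadecan-1-ol
Conditions: H2 (50 bar), [Ir(cod)(L)][B(C6H3(CF3)2)4] (1 mol %; L = enantiopure 2-aryl-cyclopenta[b]pyridin-7-yl phosphinite N,P ligand), CH2Cl2, 25 °C
Reagents that add atoms: none
Why: Iridium N,P-ligand-catalysed asymmetric hydrogenation of (E)-trisubstituted olefins is catalyst-controlled, so with the ligand enantiomer that gives (S) from an (E)-olefin the three stereogenic olefins should be reduced with the same facial sense in one event (the terminal isopropylidene gives no stereocentre).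

Step 8
Reactants: 13 (3S,7S,11S)-3,7,11,15-tetramethylhexadecan-1-ol
Product: 14 (3S,7S,11S)-1-bromo-3,7,11,15-tetramethylhexadecane
Conditions: CBr4, PPh3, CH2Cl2, 0 °C
Reagents that add atoms: carbon tetrabromide, BrC(Br)(Br)Br
Why: Appel bromination of a primary alcohol should proceed cleanly, remote from all stereocentres.

Step 9
Reactants: 14 (3S,7S,11S)-1-bromo-3,7,11,15-tetramethylhexadecane
Product: 16 (4S,8S,12S)-4,8,12,16-tetramethylheptadecan-1-ol, via Grignard reagent 15 (not isolated)
Conditions: Mg, THF, 40 °C; then (CH2O)n, 0 → 25 °C; aq. NH4Cl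
Reagents that add atoms: paraformaldehyde (formaldehyde), C=O
Why: Grignard addition to formaldehyde should add the one carbon that later becomes the allylic CH2 of the chain.

Step 10
Reactants: 16 (4S,8S,12S)-4,8,12,16-tetramethylheptadecan-1-ol
Product: 17 (4S,8S,12S)-1-bromo-4,8,12,16-tetramethylheptadecane
Conditions: CBr4, PPh3, CH2Cl2, 0 °C
Reagents that add atoms: carbon tetrabromide, BrC(Br)(Br)Br
Why: Appel bromination, as in step 8.

Step 11
Reactants: 17 (4S,8S,12S)-1-bromo-4,8,12,16-tetramethylheptadecane, 18 propyne and 19 oxirane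
Product: 23 (3Z,8S,12S,16S)-4,8,12,16,20-pentamethylhenicos-3-en-1-ol, via alkylmagnesium bromide 20 (not isolated), via alkylcopper 21 (not isolated), via (Z)-alkenylcopper 22 (not isolated)
Conditions: Mg, Et2O; CuBr·SMe2, Et2O/Me2S, −40 °C; propyne, −25 °C; LiC≡C-n-Pr, oxirane, −40 → 0 °C; aq. NH4Cl
Reagents that add atoms: none
Why: Normant carbocupration: the alkylcopper should add syn across propyne with the alkyl group on the internal carbon, and the alkenylcopper (as a mixed alkynyl cuprate) should open oxirane with retention, so the long chain and the CH2CH2OH arm end up cis, giving the (Z)-olefin.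

Step 12
Reactants: 23 (3Z,8S,12S,16S)-4,8,12,16,20-pentamethylhenicos-3-en-1-ol
Product: 24 (3Z,8S,12S,16S)-1-iodo-4,8,12,16,20-pentamethylhenicos-3-ene
Conditions: I2, PPh3, imidazole, CH2Cl2, 0 °C
Reagents that add atoms: iodine, II
Why: Appel iodination of the homoallylic primary alcohol under neutral conditions should not touch the olefin geometry.

Step 13
Reactants: 24 (3Z,8S,12S,16S)-1-iodo-4,8,12,16,20-pentamethylhenicos-3-ene and 11 (1R)-N-methoxy-N,4-dimethylcyclohex-3-ene-1-carboxamide
Product: 26 (4Z,9S,13S,17S)-5,9,13,17,21-pentamethyl-1-[(1R)-4-methylcyclohex-3-en-1-yl]docos-4-en-1-one, via alkyllithium 25 (not isolated)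
Conditions: t-BuLi (2.1 equiv), Et2O/pentane, −78 °C; then 11, −78 → 0 °C; aq. NH4Cl
Reagents that add atoms: none
Why: Iodine–lithium exchange followed by Weinreb ketone synthesis: the chelated tetrahedral adduct should prevent over-addition, and at −78 °C addition should outrun deprotonation at the ring stereocentre.

Step 14
Reactants: 26 (4Z,9S,13S,17S)-5,9,13,17,21-pentamethyl-1-[(1R)-4-methylcyclohex-3-en-1-yl]docos-4-en-1-one
Product: 27 (4R)-1-methyl-4-[(5Z,10S,14S,18S)-6,10,14,18,22-pentamethyltricosa-1,5-dien-2-yl]cyclohex-1-ene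
Conditions: Zn, CH2Br2, TiCl4, THF/CH2Cl2, 0 → 25 °C
Reagents that add atoms: dibromomethane, BrCBr
Why: Takai–Lombardo methylenation is a non-basic carbonyl olefination and should turn the enolisable ketone into the 1,1-disubstituted olefin without epimerising the neighbouring ring stereocentre.

**Compound list**

1 | (R)-4-benzyloxazolidin-2-one | O=C1N[C@H](Cc2ccccc2)CO1 | starting material
2 | 5-methylhex-4-enoic acid | CC(C)=CCCC(=O)O | starting material
3 | 5-methylhex-4-enoic pivalic anhydride | CC(C)=CCCC(=O)OC(=O)C(C)(C)C | intermediate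
4 | (R)-4-benzyl-3-(5-methylhex-4-enoyl)oxazolidin-2-one | CC(C)=CCCC(=O)N1[C@H](Cc2ccccc2)COC1=O | intermediate
5 | trichlorotitanium (Z)-enolate of 4 | CC(C)=CC/C=C(\O[Ti](Cl)(Cl)Cl)N1[C@H](Cc2ccccc2)COC1=O | intermediate
6 | (R)-4-benzyl-3-[(2S)-2-(hydroxymethyl)-5-methylhex-4-enoyl]oxazolidin-2-one | CC(C)=CC[C@@H](CO)C(=O)N1[C@H](Cc2ccccc2)COC1=O | intermediate
7 | (R)-4-benzyl-3-[(2R)-2-(iodomethyl)-5-methylhex-4-enoyl]oxazolidin-2-one | CC(C)=CC[C@@H](CI)C(=O)N1[C@H](Cc2ccccc2)COC1=O | intermediate
8 | (R)-4-benzyl-3-[(2R,4RS)-4-chloro-2-(iodomethyl)-5-methylhex-5-enoyl]oxazolidin-2-one | C=C(C)C(Cl)C[C@@H](CI)C(=O)N1[C@H](Cc2ccccc2)COC1=O | intermediate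
9 | alkylzinc iodide from 8 (CH2ZnI in place of CH2I) | C=C(C)C(Cl)C[C@@H](C[Zn]I)C(=O)N1[C@H](Cc2ccccc2)COC1=O | intermediate
10 | (R)-4-benzyl-3-[(1R)-4-methylcyclohex-3-ene-1-carbonyl]oxazolidin-2-one | O=C([C@H]1CC=C(C)CC1)N1[C@H](Cc2ccccc2)COC1=O | intermediate
11 | (1R)-N-methoxy-N,4-dimethylcyclohex-3-ene-1-carboxamide | CON(C)C(=O)[C@H]1CC=C(C)CC1 | intermediate
12 | (2E,6E,10E)-3,7,11,15-tetramethylhexadeca-2,6,10,14-tetraen-1-ol (geranylgeraniol) | CC(C)=CCC/C(C)=C/CC/C(C)=C/CC/C(C)=C/CO | starting material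
13 | (3S,7S,11S)-3,7,11,15-tetramethylhexadecan-1-ol | OCC[C@@H](C)CCC[C@@H](C)CCC[C@@H](C)CCCC(C)C | intermediate
14 | (3S,7S,11S)-1-bromo-3,7,11,15-tetramethylhexadecane | BrCC[C@@H](C)CCC[C@@H](C)CCC[C@@H](C)CCCC(C)C | intermediate
15 | Grignard reagent of 14 | Br[Mg]CC[C@@H](C)CCC[C@@H](C)CCC[C@@H](C)CCCC(C)C | intermediate
16 | (4S,8S,12S)-4,8,12,16-tetramethylheptadecan-1-ol | OCCC[C@@H](C)CCC[C@@H](C)CCC[C@@H](C)CCCC(C)C | intermediate
17 | (4S,8S,12S)-1-bromo-4,8,12,16-tetramethylheptadecane | BrCCC[C@@H](C)CCC[C@@H](C)CCC[C@@H](C)CCCC(C)C | intermediate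
18 | propyne | CC#C | starting material
19 | oxirane | C1CO1 | starting material
20 | Grignard reagent of 17 | Br[Mg]CCC[C@@H](C)CCC[C@@H](C)CCC[C@@H](C)CCCC(C)C | intermediate
21 | alkylcopper from 20 | [Cu]CCC[C@@H](C)CCC[C@@H](C)CCC[C@@H](C)CCCC(C)C | intermediate
22 | (Z)-alkenylcopper from 21 and propyne (Cu cis to the long chain) | [Cu]/C=C(/C)CCC[C@@H](C)CCC[C@@H](C)CCC[C@@H](C)CCCC(C)C | intermediate
23 | (3Z,8S,12S,16S)-4,8,12,16,20-pentamethylhenicos-3-en-1-ol | OCC/C=C(/C)CCC[C@@H](C)CCC[C@@H](C)CCC[C@@H](C)CCCC(C)C | intermediate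
24 | (3Z,8S,12S,16S)-1-iodo-4,8,12,16,20-pentamethylhenicos-3-ene | ICC/C=C(/C)CCC[C@@H](C)CCC[C@@H](C)CCC[C@@H](C)CCCC(C)C | intermediate
25 | alkyllithium from 24 | [Li]CC/C=C(/C)CCC[C@@H](C)CCC[C@@H](C)CCC[C@@H](C)CCCC(C)C | intermediate
26 | (4Z,9S,13S,17S)-5,9,13,17,21-pentamethyl-1-[(1R)-4-methylcyclohex-3-en-1-yl]docos-4-en-1-one | O=C(CC/C=C(/C)CCC[C@@H](C)CCC[C@@H](C)CCC[C@@H](C)CCCC(C)C)[C@H]1CC=C(C)CC1 | intermediate
27 | (4R)-1-methyl-4-[(5Z,10S,14S,18S)-6,10,14,18,22-pentamethyltricosa-1,5-dien-2-yl]cyclohex-1-ene | C=C(CC/C=C(/C)CCC[C@@H](C)CCC[C@@H](C)CCC[C@@H](C)CCCC(C)C)[C@H]1CC=C(C)CC1 | target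

**Step count and risks**

Total steps: 14. Longest linear sequence: 8 steps (steps 1–6, 13, 14 from 1 and 2; equally steps 7–14 from 12).

Step 5 (zinc insertion and copper-catalysed SN2′ ring closure). Zinc may also insert into the allylic C–Cl bond, or the alkylcopper may be protonated before it reaches the olefin terminus, so that reduced open-chain material forms instead of the ring. The fallback sets out from 6 and comes back at 10. CBr4/PPh3 would give (R)-4-benzyl-3-[(2R)-2-(bromomethyl)-5-methylhex-4-enoyl]oxazolidin-2-one F1. Aqueous hypochlorous acid (Ca(OCl)2, CO2, CH2Cl2/H2O, 0 °C) would then perform the transposing ene-chlorination to (R)-4-benzyl-3-[(2R,4RS)-2-(bromomethyl)-4-chloro-5-methylhex-5-enoyl]oxazolidin-2-one F2. The ring would be closed by nickel-catalysed reductive cross-electrophile coupling (NiBr2·glyme, 4,4′-di-tert-butyl-2,2′-bipyridine, Mn powder, DMA, 25 °C, high dilution). Here zerovalent nickel ionises the allylic chloride to an allylnickel species that captures the alkyl radical from the C–Br bond; no organozinc is needed and both chloride epimers should converge on 10.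

Step 11 (three-component carbocupration). The precious alkylcopper may add incompletely to propyne or be protonated, the alkenylcopper may open oxirane sluggishly, and warming may erode the Z purity. The fallback sets out from 14 and 11 and comes back at 26.
- 1,3-Dilithiopropyne (from propyne 18, n-BuLi 2 equiv, TMEDA) would be alkylated at its sp3 carbon by 14 to give [(6S,10S,14S)-6,10,14,18-tetramethylnonadec-1-yn-1-yl]lithium F3.
- Trapping in the same flask with ClCO2Me would give methyl (7S,11S,15S)-7,11,15,19-tetramethylicos-2-ynoate F4.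
- Syn conjugate addition of Me2CuLi (THF, −78 °C, cold quench) should give methyl (2Z,7S,11S,15S)-3,7,11,15,19-pentamethylicos-2-enoate F5.
- i-Bu2AlH would give (2Z,7S,11S,15S)-3,7,11,15,19-pentamethylicos-2-en-1-ol F6, and CBr4/PPh3 would give (2Z,7S,11S,15S)-1-bromo-3,7,11,15,19-pentamethylicos-2-ene F7.
- On the ring side 11 and MeMgBr would give 1-[(1R)-4-methylcyclohex-3-en-1-yl]ethan-1-one F8.
- Its kinetic lithium enolate of F8 F9 (LiN(i-Pr)2, THF, −78 °C, deprotonation at CH3) would be alkylated by F7 to give 26.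

Step 2 (hydroxymethylation). The electron-rich prenyl olefin may attack titanium-activated formaldehyde in a Prins-type reaction, or facial selectivity may erode, on the one step that sets the ring configuration. The fallback sets out from 4 and comes back at 6. It avoids the Lewis acid: the sodium (Z)-enolate of 4 F10 (NaN(SiMe3)2, THF, −78 °C) would be alkylated with 4-methoxybenzyl chloromethyl ether under the same auxiliary control to give (R)-4-benzyl-3-[(2S)-2-{[(4-methoxybenzyl)oxy]methyl}-5-methylhex-4-enoyl]oxazolidin-2-one F11. Oxidative removal of the 4-methoxybenzyl group with DDQ (CH2Cl2/H2O) would then give 6.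

**Further compounds**

F1 | step 5 | (R)-4-benzyl-3-[(2R)-2-(bromomethyl)-5-methylhex-4-enoyl]oxazolidin-2-one | CC(C)=CC[C@@H](CBr)C(=O)N1[C@H](Cc2ccccc2)COC1=O
F2 | step 5 | (R)-4-benzyl-3-[(2R,4RS)-2-(bromomethyl)-4-chloro-5-methylhex-5-enoyl]oxazolidin-2-one | C=C(C)C(Cl)C[C@@H](CBr)C(=O)N1[C@H](Cc2ccccc2)COC1=O
F3 | step 11 | [(6S,10S,14S)-6,10,14,18-tetramethylnonadec-1-yn-1-yl]lithium | [Li]C#CCCC[C@@H](C)CCC[C@@H](C)CCC[C@@H](C)CCCC(C)C
F4 | step 11 | methyl (7S,11S,15S)-7,11,15,19-tetramethylicos-2-ynoate | COC(=O)C#CCCC[C@@H](C)CCC[C@@H](C)CCC[C@@H](C)CCCC(C)C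
F5 | step 11 | methyl (2Z,7S,11S,15S)-3,7,11,15,19-pentamethylicos-2-enoate | COC(=O)/C=C(/C)CCC[C@@H](C)CCC[C@@H](C)CCC[C@@H](C)CCCC(C)C
F6 | step 11 | (2Z,7S,11S,15S)-3,7,11,15,19-pentamethylicos-2-en-1-ol | OC/C=C(/C)CCC[C@@H](C)CCC[C@@H](C)CCC[C@@H](C)CCCC(C)C
F7 | step 11 | (2Z,7S,11S,15S)-1-bromo-3,7,11,15,19-pentamethylicos-2-ene | BrC/C=C(/C)CCC[C@@H](C)CCC[C@@H](C)CCC[C@@H](C)CCCC(C)C
F8 | step 11 | 1-[(1R)-4-methylcyclohex-3-en-1-yl]ethan-1-one | CC(=O)[C@H]1CC=C(C)CC1
F9 | step 11 | lithium enolate of F8 | [Li]OC(=C)[C@H]1CC=C(C)CC1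
F10 | step 2 | sodium (Z)-enolate of 4 | CC(C)=CC/C=C(\O[Na])N1[C@H](Cc2ccccc2)COC1=O
F11 | step 2 | (R)-4-benzyl-3-[(2S)-2-{[(4-methoxybenzyl)oxy]methyl}-5-methylhex-4-enoyl]oxazolidin-2-one | COc1ccc(COC[C@H](CC=C(C)C)C(=O)N2[C@H](Cc3ccccc3)COC2=O)cc1
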